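**Plan**

1. The retrosynthesis first cuts the two ester C–O bonds (10-O-angelate by inverting esterification, 6-O-benzoate by acylation), then returns C10–OH and C6–OH to ketones and C8=C9 to the saturated C10 ketone.
2. Enabling feature: the seven-membered ring (C1, C5, C6, C7, C8, C9, C10) carries oxygen on C6 and C10, the two atoms flanking the ring fusion C5–C1. It is therefore a cycloheptane-1,4-dione, the glycol-cleavage product of a cis-cyclobutane-1,2-diol; re-joining C6–C10 gives a 5-4-5 tricycle whose cyclopentane C6–C10 is the future seven-membered ring.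
3. The tricycle is cut across the cyclobutane ([2+2]) into (R)-4-silyloxy-3-methylcyclopentenone (ring A, C1 methyl, C4 carbonyl) and 4-methyl-1,2-bis(trimethylsilyloxy)cyclopentene (C6–C10, C8 methyl).
4. Forward: ring A is bought; the photocycloaddition adds the cyclobutane and the five-membered ring; the C4 isopropyl carbinol is built on the rigid tricycle; diol cleavage expands the five-membered ring to seven; then the trans ring fusion, C6, C8=C9 and C10 are set.
5. Stereochemistry: one bought C–O stereocentre (erased in step 5) directs the photocycloaddition (C1, C5). C4 comes from convex-face epoxidation, C5 from equilibration, C6 from hydride delivery by the C4 hydroxyl, and C10 from hydride attack anti to the C1 methyl followed by SN2 inversion.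

Key step: step 10

**Remarks**

- Daucane numbering is used throughout: C1 quaternary ring-fusion carbon (methyl), C2 and C3 methylenes of ring A, C4 carbinol carbon (isopropyl), C5 ring-fusion CH, C6 CH–OBz, C7 CH2, C8 C(Me)=, C9 =CH, C10 CH–OAng. β is the face of the C1 methyl group.
- The C8 methyl stereocentre of compounds 6 to 18 is expected to form as a mixture of epimers and is written without a descriptor; both epimers converge when C8 becomes trigonal in step 14.
- Compound 1, dimethyl 3-methylglutarate (4) and angelic acid are taken as commercial.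

**Route**

Step 1
Reactants: 1 (4R)-4-(tert-butyldimethylsilyloxy)cyclopent-2-en-1-one
Product: 2 (3R,4R)-4-(tert-butyldimethylsilyloxy)-3-methyl-1-(trimethylsilyloxy)cyclopent-1-ene
Conditions: Me2CuLi (from MeLi, CuI), TMSCl, THF, −78 °C
Reagents that add atoms: lithium dimethylcuprate [Li+].C[Cu-]C; chlorotrimethylsilane C[Si](C)(C)Cl
Why: Conjugate addition of the Gilman cuprate anti to the silyloxy group, with TMSCl trapping the enolate regiospecifically before it can equilibrate and expel the β-silyloxy group.

Step 2
Reactants: 2 silyl enol ether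
Product: 3 (4R)-4-(tert-butyldimethylsilyloxy)-3-methylcyclopent-2-en-1-one
Conditions: Pd(OAc)2 (1.05 equiv), MeCN, 23 °C
Reagents that add atoms: none
Why: Saegusa–Ito oxidation, in which the palladium enolate loses the C3 hydrogen by β-hydride elimination and restores the enone with the new methyl group on the β-carbon; the silyloxy stereocentre is not involved.

Step 3
Reactants: 4 dimethyl 3-methylpentanedioate
Product: 5 4-methyl-1,2-bis(trimethylsilyloxy)cyclopent-1-ene
Conditions: Na, TMSCl, toluene, reflux
Reagents that add atoms: chlorotrimethylsilane C[Si](C)(C)Cl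
Why: Acyloin condensation under Rühlmann conditions, the enediolate being silylated in situ to the bis(silyl) enediol ether.

Step 4
Reactants: 3 silyloxy enone; 5 bis(silyloxy)cyclopentene
Product: 6 cis-anti-cis 5-4-5 photoadduct (C4 ketone, 2β-OTBS, 1β-methyl, 5β-H, 6α,10α-bis(trimethylsilyloxy))
Conditions: hν (Pyrex, λ > 300 nm), alkene partner in excess, hexane, −20 °C
Reagents that add atoms: none
Why: [2+2] photocycloaddition of the triplet cyclopentenone to the electron-rich symmetrical alkene; the alkene adds to the enone face anti to the C2 silyloxy group, which sets C1 (quaternary) and C5 in one event, the four-membered ring forces both ring fusions to be cis, and the two five-membered rings take the less crowded anti arrangement.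

Step 5
Reactants: 6 photoadduct
Product: 8 saturated tricyclic ketone, via tricyclic enone 7 (not isolated)
Conditions: DBU, THF, 23 °C; then H2 (1 atm), Pd/C (palladium on carbon)
Reagents that add atoms: none
Why: E1cB elimination of the β-silyloxy group (enolization towards C3) erases the directing stereocentre, and hydrogenation of the resulting disubstituted enone C=C gives the saturated ketone without touching the silyl ethers.

Step 6
Reactants: 8 saturated tricyclic ketone
Product: 10 C3=C4 enol triflate, via potassium enolate 9 (not isolated)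
Conditions: KN(SiMe3)2, THF, −78 °C; then PhNTf2, −78 to 0 °C
Reagents that add atoms: N-phenylbis(trifluoromethanesulfonimide) O=S(=O)(N(c1ccccc1)S(=O)(=O)C(F)(F)F)C(F)(F)F
Why: Kinetic deprotonation occurs only at C3, because an enolate towards C5 would place a double bond at the cyclobutane ring fusion, and O-triflation gives the regiodefined enol triflate.

Step 7
Reactants: 10 enol triflate
Product: 11 4-isopropyl-Δ3 tricyclic alkene
Conditions: i-PrMgCl, Fe(acac)3 (5 mol%), THF/NMP, −30 °C
Reagents that add atoms: isopropylmagnesium chloride CC(C)[Mg]Cl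
Why: Iron-catalysed Kumada-type coupling of an alkenyl triflate with an alkyl Grignard reagent replaces the triflate by isopropyl at low temperature and fixes the double bond at C3=C4; the silyl ethers are inert.

Step 8
Reactants: 11 tricyclic alkene
Product: 12 3β,4β-epoxide
Conditions: dimethyldioxirane, acetone/CH2Cl2, −20 °C
Reagents that add atoms: dimethyldioxirane CC1(C)OO1
Why: Neutral epoxidation takes place on the convex face of the bicyclo[3.2.0]heptene unit (the face of H5 and the C1 methyl), because the concave face is covered by the cyclobutane and its two silyloxy groups; this places the C4 oxygen cis to the C1 methyl.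

Step 9
Reactants: 12 epoxide
Product: 14 tricyclic triol, via silylated tertiary alcohol 13 (not isolated)
Conditions: LiEt3BH, THF, 0 to 40 °C; then MeOH, K2CO3, 23 °C
Reagents that add atoms: none
Why: Hydride opens the trisubstituted epoxide by SN2 attack at the secondary carbon C3, leaving the tertiary C4–O bond (4β-OH, 4α-isopropyl) untouched, and mild methanolysis then removes both trimethylsilyl ethers.

Step 10
Reactants: 14 tricyclic triol
Product: 15 cis-fused 4β-hydroxy-5β-daucane-6,10-dione
Conditions: Pb(OAc)4, CH2Cl2, 0 °C
Reagents that add atoms: none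
Why: Criegee glycol cleavage: the cis-1,2-diol on the edge C6–C10 forms a five-membered cyclic lead diester, which fragments in a concerted two-electron step to the carbonyl groups C6=O and C10=O. The cleaved bond is shared by the cyclobutane (C1, C5, C6, C10) and the cyclopentane (C6 to C10), so the cyclopentane gains the two atoms C5 and C1 and becomes the seven-membered ring; no ring is closed by bond formation, the ring arises by scission of the zero-atom bridge of a bicyclo[3.2.0]heptane. The closest known reaction type is the photocycloaddition/glycol-cleavage route from cyclopentenones and 1,2-bis(silyloxy)cyclopentenes to bicyclo[5.3.0]decane-2,5-diones. No stereocentre is created: C6 and C10 become trigonal, and C1, C4 and C5 are carried over unchanged, so the product should be the cis-fused dione. The step needs chemoselectivity for the vicinal diol over the tertiary C4 hydroxyl; only the cis-1,2-diol can chelate lead, and release of the cyclobutane strain should make its cleavage fast at 0 °C.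

Step 11
Reactants: 15 cis-fused dione
Product: 16 trans-fused 4β-hydroxy-5α-daucane-6,10-dione
Conditions: p-TsOH·H2O (10 mol%), CH2Cl2, 23 °C
Reagents that add atoms: none
Why: Acid-catalysed enolization of the C6 ketone towards C5 equilibrates the ring fusion; the trans epimer should be favoured because C6 moves from cis to the isopropyl group to cis to the C4 hydroxyl (hydrogen bond to the C6 carbonyl), and acid is chosen because an alkoxide under basic conditions would open the retro-aldol channel of the β-hydroxy ketone.

Step 12
Reactants: 16 trans-fused dione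
Product: 17 4β,6α-dihydroxy-5α-daucan-10-one
Conditions: Me4NBH(OAc)3, MeCN/AcOH (1:1), −30 °C
Reagents that add atoms: none
Why: Evans–Saksena reduction: the borohydride binds to the C4 hydroxyl, which is cis to C6 in the trans-fused ketol, and delivers hydride intramolecularly to the β face of the C6 carbonyl to give the 6α (equatorial) alcohol, while the C10 ketone has no suitably placed hydroxyl and is not reduced by this reagent.

Step 13
Reactants: 17 diol ketone
Product: 18 6α-benzoyloxy-4β-hydroxy-5α-daucan-10-one
Conditions: BzCl, pyridine, DMAP (cat.), CH2Cl2, 0 to 23 °C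
Reagents that add atoms: benzoyl chloride O=C(Cl)c1ccccc1
Why: Acylation of the secondary 6α-hydroxyl; the tertiary C4 hydroxyl is too hindered to react under these conditions.

Step 14
Reactants: 18 benzoate ketone
Product: 19 6α-benzoyloxy-4β-hydroxy-5α-dauc-8-en-10-one
Conditions: IBX, DMSO/toluene, 75 °C
Reagents that add atoms: none
Why: IBX dehydrogenation of a ketone through its enol; the C10 ketone can enolize only towards C9 because C1 is quaternary, so the C8=C9 enone should form regiospecifically and both C8 epimers converge.

Step 15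
Reactants: 19 enone
Product: 20 6α-benzoyloxy-5α-dauc-8-ene-4β,10β-diol
Conditions: NaBH4, CeCl3·7H2O, MeOH, −40 °C
Reagents that add atoms: none
Why: Luche 1,2-reduction; hydride is expected to add to C10 from the α face, anti to the axial C1 methyl group on the adjacent carbon, giving the 10β (pseudo-equatorial) allylic alcohol, the epimer required for the inverting esterification.

Step 16
Reactants: 20 10β-allylic alcohol
Product: 21 target (1S,4R,5S,6S,10R)-10α-angeloyloxy-6α-benzoyloxy-5α-dauc-8-en-4β-ol
Conditions: angelic acid, PPh3, DIAD, toluene, 0 to 23 °C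
Reagents that add atoms: angelic acid C/C=C(/C)C(=O)O
Why: Mitsunobu esterification: the 10β-oxyphosphonium group is displaced by angelate from the open α face (SN2 at an allylic carbon), inverting C10 to the 10α-ester, while the neutral conditions should preserve the (Z)-geometry of the angelate and leave the tertiary C4 hydroxyl untouched.

**Compound list**

1 | (4R)-4-(tert-butyldimethylsilyloxy)cyclopent-2-en-1-one | O=C1C=C[C@H](O[Si](C)(C)C(C)(C)C)C1 | starting material
2 | (3R,4R)-4-(tert-butyldimethylsilyloxy)-3-methyl-1-(trimethylsilyloxy)cyclopent-1-ene (methyl trans to OTBS) | C[Si](C)(C)OC1=C[C@@H](C)[C@H](O[Si](C)(C)C(C)(C)C)C1 | intermediate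
3 | (4R)-4-(tert-butyldimethylsilyloxy)-3-methylcyclopent-2-en-1-one | O=C1C=C(C)[C@H](O[Si](C)(C)C(C)(C)C)C1 | intermediate
4 | dimethyl 3-methylpentanedioate (dimethyl 3-methylglutarate) | COC(=O)CC(C)CC(=O)OC | starting material
5 | 4-methyl-1,2-bis(trimethylsilyloxy)cyclopent-1-ene | CC1CC(O[Si](C)(C)C)=C(O[Si](C)(C)C)C1 | intermediate
6 | cis-anti-cis 5-4-5 photoadduct: cyclopentanone ring A (C4=O, C3H2, C2 β-OTBS, C1 β-methyl, C5 β-H) fused at C1–C5 to the cyclobutane C1–C5–C6–C10, itself fused at C6–C10 to the cyclopentane C6–C7–C8(Me)–C9–C10; 6α,10α-bis(trimethylsilyloxy) | O=C1C[C@@H](O[Si](C)(C)C(C)(C)C)[C@@]2(C)[C@@H]1[C@]3(O[Si](C)(C)C)CC(C)C[C@]23O[Si](C)(C)C | intermediate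
7 | tricyclic C2=C3 enone (C4=O) formed from 6 by loss of the C2 silyloxy group | O=C1C=C[C@@]2(C)[C@@H]1[C@]3(O[Si](C)(C)C)CC(C)C[C@]23O[Si](C)(C)C | intermediate (not isolated)
8 | saturated tricyclic ketone (C4=O; C2 and C3 methylene; otherwise as 6) | O=C1CC[C@@]2(C)[C@@H]1[C@]3(O[Si](C)(C)C)CC(C)C[C@]23O[Si](C)(C)C | intermediate
9 | potassium C3=C4 enolate of 8 | [K+].[O-]C1=CC[C@@]2(C)[C@@H]1[C@]3(O[Si](C)(C)C)CC(C)C[C@]23O[Si](C)(C)C | intermediate (not isolated)
10 | tricyclic C3=C4 enol triflate (4-trifluoromethanesulfonyloxy) | FC(F)(F)S(=O)(=O)OC1=CC[C@@]2(C)[C@@H]1[C@]3(O[Si](C)(C)C)CC(C)C[C@]23O[Si](C)(C)C | intermediate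
11 | tricyclic 4-isopropyl-Δ3 alkene | CC(C)C1=CC[C@@]2(C)[C@@H]1[C@]3(O[Si](C)(C)C)CC(C)C[C@]23O[Si](C)(C)C | intermediate
12 | tricyclic 3β,4β-epoxide (oxygen on the face of the C1 methyl; isopropyl α) | CC(C)[C@]12O[C@H]1C[C@@]3(C)[C@@H]2[C@]4(O[Si](C)(C)C)CC(C)C[C@]34O[Si](C)(C)C | intermediate
13 | tricyclic tertiary alcohol: 4β-hydroxy-4α-isopropyl, 6α,10α-bis(trimethylsilyloxy) | CC(C)[C@]1(O)CC[C@@]2(C)[C@@H]1[C@]3(O[Si](C)(C)C)CC(C)C[C@]23O[Si](C)(C)C | intermediate (not isolated)
14 | tricyclic triol: 4β-hydroxy-4α-isopropyl, cis-6α,10α-cyclobutanediol | CC(C)[C@]1(O)CC[C@@]2(C)[C@@H]1[C@]3(O)CC(C)C[C@]23O | intermediate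
15 | cis-fused 4β-hydroxy-5β-daucane-6,10-dione (1β-methyl, 5β-H, 4α-isopropyl) | O=C1CC(C)CC(=O)[C@H]2[C@]1(C)CC[C@@]2(O)C(C)C | intermediate
16 | trans-fused 4β-hydroxy-5α-daucane-6,10-dione (1β-methyl, 5α-H) | O=C1CC(C)CC(=O)[C@@H]2[C@]1(C)CC[C@@]2(O)C(C)C | intermediate
17 | 4β,6α-dihydroxy-5α-daucan-10-one | O=C1CC(C)C[C@H](O)[C@@H]2[C@]1(C)CC[C@@]2(O)C(C)C | intermediate
18 | 6α-benzoyloxy-4β-hydroxy-5α-daucan-10-one | O=C1CC(C)C[C@H](OC(=O)c2ccccc2)[C@@H]2[C@]1(C)CC[C@@]2(O)C(C)C | intermediate
19 | 6α-benzoyloxy-4β-hydroxy-5α-dauc-8-en-10-one | O=C1C=C(C)C[C@H](OC(=O)c2ccccc2)[C@@H]2[C@]1(C)CC[C@@]2(O)C(C)C | intermediate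
20 | 6α-benzoyloxy-5α-dauc-8-ene-4β,10β-diol | O[C@H]1C=C(C)C[C@H](OC(=O)c2ccccc2)[C@@H]2[C@]1(C)CC[C@@]2(O)C(C)C | intermediate
21 | (1S,4R,5S,6S,10R)-10α-angeloyloxy-6α-benzoyloxy-5α-dauc-8-en-4β-ol | C/C=C(/C)C(=O)O[C@@H]1C=C(C)C[C@H](OC(=O)c2ccccc2)[C@@H]2[C@]1(C)CC[C@@]2(O)C(C)C | target

**Step count and risks**

Total step count: 16. Longest linear sequence: 15 steps (1 to 21 through steps 1, 2 and 4 to 16; step 3 makes the second photo partner).

Steps most likely to fail:

Step 16. The SN2 displacement at the neopentylic allylic carbon C10 by the weakly acidic, hindered angelic acid may be slow, so that elimination to a diene, SN2′ attack at C8 or phosphine-induced Z to E isomerization of the acid competes. The fallback sets out from 20 and returns at 21. The Mitsunobu reaction is run with chloroacetic acid (a stronger, smaller pronucleophile) to give the inverted 10α-chloroacetate of the 6α-benzoate F1. The chloroacetyl group is removed with thiourea and NaHCO3 in ethanol, which leaves the benzoate, to give 6α-benzoyloxy-5α-dauc-8-ene-4β,10α-diol F2. The angelate is then introduced by O-acylation with retention, using the mixed anhydride of angelic acid and 2,4,6-trichlorobenzoyl chloride (Et3N, toluene, 80 °C), so that angelate no longer has to act as a nucleophile.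

Step 11. During equilibration of the ring fusion, the β-hydroxy ketone may instead dehydrate to the C4=C5 enone or undergo retro-aldol opening of ring A. The fallback sets out from 13 (isolated after aqueous work-up instead of being methanolysed) and returns at 16. The tertiary hydroxyl is capped with MOMCl and i-Pr2NEt to give the methoxymethyl ether F3, which can neither form an alkoxide nor leave easily. Methanolysis (K2CO3, MeOH) gives the cyclobutanediol F4, and Pb(OAc)4 cleavage gives the cis-fused 4β-methoxymethoxy dione F5. The ring fusion is now equilibrated under base (DBU, toluene, 40 °C), where no retro-aldol is possible, to the trans-fused dione F6. Mild acid methanolysis (HCl cat., MeOH, 0 °C) removes the acetal and gives 16.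

Step 7. Coupling of the secondary Grignard reagent at the hindered alkenyl triflate may be outrun by β-hydride transfer (reduction of the triflate to the plain alkene) or by isomerization of the isopropyl group. The fallback sets out from 8 and returns at 11. Isopropylmagnesium chloride premixed with anhydrous CeCl3 (THF, −78 °C) adds to the ketone from the convex face to give the tertiary alcohol with 4α-hydroxy and 4β-isopropyl groups F7. Syn-dehydration with the Burgess reagent follows; only a C3 hydrogen and the isopropyl methine are syn to the hydroxyl (H5 is anti), so the product is alkene 11, from which any isopropylidene isomer would be separated.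

**Further compounds**

F1 | step 16 | 6α-benzoyloxy-10α-chloroacetoxy-5α-dauc-8-en-4β-ol | O=C(CCl)O[C@@H]1C=C(C)C[C@H](OC(=O)c2ccccc2)[C@@H]2[C@]1(C)CC[C@@]2(O)C(C)C
F2 | step 16 | 6α-benzoyloxy-5α-dauc-8-ene-4β,10α-diol | O[C@@H]1C=C(C)C[C@H](OC(=O)c2ccccc2)[C@@H]2[C@]1(C)CC[C@@]2(O)C(C)C
F3 | step 11 | tricyclic 4β-methoxymethoxy-4α-isopropyl-6α,10α-bis(trimethylsilyloxy) compound (MOM ether of 13) | CC(C)[C@]1(OCOC)CC[C@@]2(C)[C@@H]1[C@]3(O[Si](C)(C)C)CC(C)C[C@]23O[Si](C)(C)C
F4 | step 11 | tricyclic 4β-methoxymethoxy-6α,10α-diol | CC(C)[C@]1(OCOC)CC[C@@]2(C)[C@@H]1[C@]3(O)CC(C)C[C@]23O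
F5 | step 11 | cis-fused 4β-methoxymethoxy-5β-daucane-6,10-dione | O=C1CC(C)CC(=O)[C@H]2[C@]1(C)CC[C@@]2(OCOC)C(C)C
F6 | step 11 | trans-fused 4β-methoxymethoxy-5α-daucane-6,10-dione | O=C1CC(C)CC(=O)[C@@H]2[C@]1(C)CC[C@@]2(OCOC)C(C)C
F7 | step 7 | tricyclic tertiary alcohol with 4α-hydroxy and 4β-isopropyl (C4 epimer of 13) | CC(C)[C@@]1(O)CC[C@@]2(C)[C@@H]1[C@]3(O[Si](C)(C)C)CC(C)C[C@]23O[Si](C)(C)C
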